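The data were generated by integration from invented constants; noise was put on by code.

If each turnover spends two nucleophile, one reacting and one taken up as protonated nucleophile, the 1.31 equiv you charge has to be counted in turnovers before you get your quick number. The runs do not show that binding, so the two per turnover is my guess.

| setting | beta | flask |
|---|---|---|
| electrophile | 0.085 M | 0.085 M |
| nucleophile | 0.111 M (fed, over 50 min) | 0.111 M (fed, over 50 min) |
| free base | 0.128 M | 0.128 M |
| remark | the very flask that is asked about, followed so far |  |
| time |  | 4.0 h |

beta run (percent of the electrophile charged)

| time / min | electrophile / % | product / % |
|---|---|---|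
| 8.00 | 96 | 0 |
| 12.0 | 90 | 5 |
| 20.0 | 82 | 6 |
| 25.0 | 72 | 12 |
| 40.0 | 52 | 27 |
| 60.0 | 27 | 40 |
| 90.0 | 18 | 46 |

(scatter of a reading: 1.5 percentage points)

- a reading or a percentage of product counts all its forms, free or not
- what has gone from electrophile into another species counts as reacted, even if it can come back
- a reading of electrophile is of its free form alone
- the earlier runs do not show how much of nucleophile is bound; that part of a forecast is a guess

1. part of the electrophile that has reacted at 4.0 h
2. share of the unused nucleophile that is free and not bound as protonated nucleophile, at 4.0 h

At the last reading of the beta run, the electrophile lost stands to the product as 1.78 to 1, a ratio that carries the scatter of those readings. Holding that ratio, I count the turnovers each charge can pay for, in percent of the electrophile charged: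

turnover budget of the nucleophile = [nucleophile] / (2 [electrophile]) = 65.3%

product when the electrophile is used up = 1 / 1.78 = 56.1%

This turnover budget is the product that the nucleophile charge pays for at two per turnover. It stands above the electrophile's line, so I expect the electrophile to give out first, with c above the 82.0% already reacted. With T the turnovers at that line, as a concentration:

free share = ([nucleophile] − 2T) / ([nucleophile] − T) = 24.7%

The forecast gives 94% reacted and 53% free, on the assumption that “nucleophile and base have similar basicity”, so its free share is higher than mine.

The flask gives 92.8% reacted and 22.8% free.

    acid set free + free base ⇌ salt of the base, settled at all times (K = 18.0 M⁻¹)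
    nucleophile + acid set free ⇌ protonated nucleophile, settled at all times (K = 68000 M⁻¹)
    electrophile + product ⇌ idle adduct, settled at all times (K = 260 M⁻¹)
    electrophile + nucleophile → acid set free + product (k = 0.00550 M⁻¹ s⁻¹)
    acid set free → by-product carried off (k = 0.00190 s⁻¹)

At 4.00 h this flask holds 57.5% product, under its budget of 65.3%, and 0.0480 M protonated nucleophile against 0.0488 M of turnovers. A neighbour flask charged with 0.067 M of nucleophile has a budget of 39.4%, below the electrophile's line of 56.1%, so the same count names nucleophile as the limiting reagent there. That neighbour reaches 39.9% product and 73.9% reacted, and still holds, unbound, 3.2% of its nucleophile and 26% of its electrophile.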